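The readings come from a simulation on assumed constants; scatter was added.

Each J leaves by one of two roads: with Z to G, or by itself to L and on to D.

| flask | J | Z | remark | time |
|---|---|---|---|---|
| red | 0.094 M | 1 M | run made earlier |  |
| grey | 0.54 M | 1 M | run made earlier |  |
| violet | 1.5 M | 1 M | run made earlier |  |
| blue | 0.50 M | 0.59 M | run made earlier |  |
| Tuesday's | 2.0 M | 1.50 M |  | 5.0 h |
| Friday's | 0.12 M | 0.300 M |  | 5.0 h |
| Thursday's | 0.50 M | 2.00 M |  | 5.0 h |
| Saturday's | 0.30 M | 0.500 M |  | 5.0 h |
| Wednesday's | 0.50 M | 1.00 M |  | 5.0 h |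

- red (time / h: G / %, D / %): 0.200: 4, 1; 0.417: 9, 0; 0.667: 13, 7; 1.33: 15, 13; 2.50: 21, 27
- grey (time / h: G / %, D / %): 0.500: 10, 2; 1.00: 13, 6; 1.50: 19, 16; 2.00: 16, 24; 2.50: 17, 26
- violet (time / h: G / %, D / %): 0.500: 10, 3; 1.00: 11, 8; 1.50: 13, 13; 2.00: 19, 21; 2.50: 17, 27
- blue (time / h: G / %, D / %): 0.200: 4, 0; 0.667: 4, 5; 1.33: 10, 11; 2.00: 12, 22; 2.50: 12, 30

(readings scatter by 1.5 percentage points)

- the flasks put in order of share of G in all that became G or D, best first, at 5.0 h (Tuesday's / Friday's / Thursday's / Saturday's / Wednesday's)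
- the share of G in all that became G or D of the flask you put first, at 5.0 h
- the share of G in all that became G or D of the flask you put last, at 5.0 h

1. First estimate. At c_Z = 1 M, the last readings of red, grey and violet put G near 18.3%. G over the rest of the J, per M of Z, is a selectivity factor: 0.224 /M.

2. Objection: does G follow c_Z? Blue, at 0.59 M, reads 12% of G and gives 0.231 /M. So it does, as far as these readings show.

3. Objection: G may be decaying. From 1.50 h to 2.50 h, G in grey and violet changes by 1 percentage point on average, and the scatter is 1.5 points. This reckoning keeps G.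

4. Objection: the share counts D, not L. In the same hour, grey and violet gain 0.120 /h of the charge as D. At 2.00 h, G and D leave 60.0%. Grey's G reads half of its level at 0.500 h, so this reckoning puts J near 6.25% at 2.00 h and L at the remainder. L therefore drains at about 0.223 /h. That makes 0.670 turnovers up to 5.0 h, leaving 30.7% undrained, so this estimate puts D near 51.0%.

5. The rule. Q, the ratio of G to D at 5.0 h per M of Z, is 0.360 /M. With the time held at 5.0 h, the share is then Q·c_Z/(1 + Q·c_Z): 41.8% for Thursday's, 26.5% for Wednesday's, 15.2% for Saturday's and 9.74% for Friday's.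

6. Objection: Tuesday's uses Z. Tuesday's makes about 0.504 M of G, a third of its Z. Its c_Z midway between start and end, 1.25 M, is still higher than Wednesday's charge, so this estimate puts Tuesday's share near 31.0%. This reckoning puts Tuesday's second.

7. The forecast gives Thursday's > Wednesday's > Tuesday's > Saturday's > Friday's, with 30% (25% to 36%) first and 9% (6.5% to 12%) last. On Tuesday's it says: “Z heavily depleted, so nearly tied with Wednesday's”. It differs from this reckoning in that pair and in Thursday's share.

The flasks give Thursday's > Tuesday's > Wednesday's > Saturday's > Friday's, with 42.2% first and 10.5% last.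

    L → D (k = 0.00440 /min)
    G → X (k = 3.30 × 10⁻⁶ /min)
    J + Z → G (k = 0.00410 /M/min)
    J → L (k = 0.0160 /min)

Thursday's still holds 21.9% as L at 5.00 h, and at 50.0 h its share is 32.7%. A flask like Friday's but with 1.2 M of Z has Q·c_Z = 0.432, so the rule gives 30.2%. That flask gives 31.4%.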